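All runs were computed with made-up constants; noise was put on by code.

I decided to follow one molecule of coupling partner and ask for its chance of ending as first product.

in all of them: substrate 0.50 M
- alder: coupling partner 1.8 equiv; run made earlier
- larch: coupling partner 4.4 equiv; run made earlier
- spring: coupling partner 1.20 equiv; time 6.0 d
- autumn: coupling partner 2.00 equiv; time 6.0 d
- winter: coupling partner 3.00 equiv; time 6.0 d

| run | time / d | first product / % |
|---|---|---|
| alder | 0.500 | 6 |
| alder | 1.04 | 12 |
| alder | 2.50 | 12 |
| alder | 6.00 | 14 |
| larch | 0.500 | 15 |
| larch | 1.04 | 17 |
| larch | 2.50 | 25 |
| larch | 6.00 | 23 |

(scatter of a reading: 1.5 percentage points)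

- what was read earlier has a scatter of 1.5 percentage points, one standard deviation

* how much first product is there at the end, in percent of the substrate charged: for each flask in turn (spring, autumn, winter)

Both runs look flat from 2.50 d on, so I averaged the last two readings of each and divided by the equivalents charged. That quotient φ, first product at the plateau per equivalent of partner, is the chance I wanted if partner is the limiting reagent, and alder gave φ = 0.0722. Larch gave 0.0545.

Was one number enough? No. Alder's φ would put larch at 31.8%, more than the 24.0% read there, against a scatter of 1.5 percentage points on a reading. A falling φ is what I expected if later partner molecules meet less substrate, so I drew a straight line through the two runs. At 3.00 equiv it gave φ = 0.0641. My reckoning was 9.16% for spring, which lies outside the range of the runs, 14.2% for autumn and 19.2% for winter.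

The forecast reads the plateau differently, “That looks like a reversible coupling”, and gives 8.4%, 13.3% and 18.7%, lower than mine in spring, in autumn and in winter.

The flasks gave 9.48%, 14.4% and 19.4%, so the forecast was right within the tolerance.

    coupling partner + first product → double product + by-product (k = 0.00384 L mol⁻¹ h⁻¹)
    substrate + coupling partner → other mono adduct + by-product (k = 0.0130 L mol⁻¹ h⁻¹)
    coupling partner + other mono adduct → double product + by-product (k = 0.00803 L mol⁻¹ h⁻¹)
    coupling partner → decomposed reagent (k = 0.0415 h⁻¹)
    substrate + coupling partner → first product + by-product (k = 0.00952 L mol⁻¹ h⁻¹)

A reversible reading needs partner standing beside substrate at the plateau; autumn at 6.00 d held 0.073% of its partner charge and 64.4% of its substrate. Autumn's φ was 0.0720, against 0.0709 on my line. Winter's φ was 0.0647, against 0.0641 on the line.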